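The red run ended with 52.1% of its charge as ring, and the teal run, charged with more starting material, ended with a lower share, 34.4%.

| flask | starting material | remark | time |
|---|---|---|---|
| red | 13 mM | run made earlier |  |
| teal | 30 mM | run made earlier |  |
| flask | 20 mM |  | 4.0 h |

| run | time / h | side product / % | ring / % | starting material / % | open dimer / % |
|---|---|---|---|---|---|
| red | 0.200 | 1.5 | 35.5 | 21.5 | 42.2 |
| red | 0.667 | 1.8 | 49.1 | 2.5 | 46.4 |
| red | 1.00 | 1.6 | 50.9 | 0.7 | 45.3 |
| red | 1.50 | 2.0 | 51.6 | 0.3 | 46.1 |
| red | 2.50 | 2.0 | 51.9 | 0.2 | 45.9 |
| red | 3.00 | 1.7 | 52.1 | 0 | 46.3 |
| red | 4.00 | 2.0 | 52.1 | 0.1 | 46.0 |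
| teal | 0.333 | 1.6 | 30.0 | 6.2 | 62.2 |
| teal | 0.500 | 1.5 | 32.3 | 2.8 | 63.3 |
| teal | 0.667 | 1.9 | 33.9 | 0.9 | 63.4 |
| teal | 1.00 | 2.1 | 34.5 | 0.3 | 63.0 |
| teal | 1.50 | 2.2 | 34.3 | 0 | 63.6 |
| teal | 2.50 | 2.4 | 34.5 | 0 | 63.5 |
| teal | 4.00 | 2.3 | 34.4 | 0 | 63.7 |

(standard deviation of a reading: 0.3 percentage points)

- percentages count the starting material that a species holds: one open dimer or side product counts as two
- candidate steps: starting material -> ring; 2 starting material -> open dimer; starting material + ring -> side product

1. the largest share of what was charged as starting material, at 4.0 h belongs to (side product / starting material / open dimer / ring)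
2. the largest share itself, whichever of these holds it, in percent of the starting material charged

My own reckoning is this. If the ring step goes with c(starting material) and the open dimer step with its square, one concentration marks the crossing, where both steps use starting material equally; above it the dimer step takes more. Call the charge divided by this crossing concentration x. With the side product step set aside, the ring formed by the time the starting material is used up is then ln(1+x)/x of the charge.

Each side product holds one ring, so the ring formed is the final ring plus half the side product. The red end gives 53.1%, which solves to about 5.95 mM. The teal end, a different charge, gives 35.5%, which solves to about 5.91 mM. The two ways differ by about 0.0400 mM, so their mean is kept as a reading: the crossing concentration 5.93 mM.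

For the flask, x is 3.37, so the ring formed is 43.7%. With side product taken as 2.15%, the mean of the two runs at 4.0 h, open dimer in the flask is reckoned at 55.2%, more than ring.

The forecast also names open dimer, at 55%, with a range of 54.2% to 55.8%, on the ground that “Ring and dimer formation compete, first order against second order”.

The flask gives open dimer at 55.2%, with ring at 42.7% and side product at 2.08%.

    starting material → ring (k = 3.80 h⁻¹)
    2 starting material → open dimer (k = 310 M⁻¹ h⁻¹)
    starting material + ring → side product (k = 21.0 M⁻¹ h⁻¹)

By 0.400 h the flask had 5.94% starting material left and already held 54.7% open dimer. By 2.00 h starting material stood at 0.00865%, and at 40.0 h the flask still held 55.2% open dimer and 42.7% ring.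

In the neighbour flask, the same flask with 8.0 mM of starting material charged and the time held, x is 1.35, so the ring formed is reckoned at 63.3%, which puts ring ahead of open dimer. That neighbour flask computes to ring in the lead, with 62.4% ring, 35.8% open dimer and 1.76% side product.

(All runs are calculated for substances that don't exist; noise was put on by code.)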